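We count the partner.

in all of them: substrate 0.20 M

| flask | partner | capture agent | remark | time |
|---|---|---|---|---|
| midnight | 0.70 equiv | 0.060 M | run made earlier |  |
| summer | 1.1 equiv | 0.060 M | run made earlier |  |
| flask | 0.500 equiv | 0.0600 M |  | 50 min |

- midnight (time / min: mono adduct / %, bis adduct / %, substrate / %): 5.00: 31.2, 4.8, 31.2; 8.00: 31.2, 4.3, 29.1; 12.0: 31.3, 4.2, 27.5; 15.0: 31.1, 4.3, 25.4; 25.0: 31.3, 4.4, 21.3; 40.0: 31.2, 4.4, 16.5; 60.0: 31.5, 4.9, 11.4
- summer (time / min: mono adduct / %, bis adduct / %, substrate / %): 5.00: 42.5, 18.6, 8.1; 8.00: 42.0, 18.2, 7.2; 12.0: 42.7, 18.7, 7.0; 15.0: 41.6, 19.0, 6.8; 25.0: 42.0, 18.8, 5.5; 40.0: 41.7, 19.5, 4.3; 60.0: 42.2, 18.9, 2.9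

(each reading ± 0.3 percentage points)

- equivalents of partner to substrate, everything else as given, that leave most mono adduct at 50 min
- the amount of mono adduct then, in percent of the substrate charged
- the amount of mono adduct with the amounts as given

- the earlier runs were read with a standard deviation of 0.3 percentage points
- a reading or a percentage of bis adduct counts all its forms, free or not

We suppose each mono adduct holds one partner and each bis adduct two. Mono plus two per bis then gives the partner the readings still show, and the charge minus that sum is what has gone elsewhere, so we work with what is left and not with what is made. In the midnight run at 25.0 min this gap is 29.9 % of the substrate charged. In the summer run, with more partner, it is 30.4 %, so the gap looks like a fixed payment.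

The second way uses no reading. The capture agent charged over the substrate charged is 30.0 %, and we call this share the capture toll, supposing one partner taken per capture agent. The two ways come from different things and lie within 0.4 percentage points of each other, so we trust the toll.

For the new flask, the partner charged minus the toll leaves 20.0 % of the substrate charged as usable partner, and mono plus two per bis should come to that. Our own reckoning commits to mono adduct a little under 20.0 %. The forecast reads the same payment, “Capture thus removes one mono-equivalent per agent”, and gives 18.2 % for this flask, with 42.3 % at 1.05 equiv as the best charge.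

The flask gives 17.0 %, and the best charge is 1.04 equiv, with 42.3 % of mono adduct.

    partner + mono adduct → bis adduct (k = 0.0670 M⁻¹ s⁻¹)
    substrate → decomposition product (k = 3.00 × 10⁻⁴ s⁻¹)
    substrate + partner → mono adduct (k = 0.270 M⁻¹ s⁻¹)
    mono adduct + capture agent → trapped intermediate (k = 3.90 M⁻¹ s⁻¹)
    crystals ⇌ bis adduct, rate k5*(cs5 - [bis adduct]) while solid is left; crystals form when [bis adduct] > cs5 (solubility = 22.0 mM, k = 3.20 s⁻¹)

In the new flask at 50.0 min the trapped intermediate stands at 30.0 %, level with the toll of 30.0 %. Partner, the limiting reagent against the substrate still standing at 20.8 %, stands at 0 %. Mono adduct, with two partner for each bis adduct at 1.49 %, comes to 20.0 % against the usable 20.0 %. The neighbouring flask with 0.850 equiv of partner has 55.0 % usable after the toll, and there mono adduct at 38.6 %, with two partner for each bis adduct at 8.22 %, comes to 55.0 %.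

The data come from a simulation from invented constants; scatter was added.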